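**Retrosynthetic overview**

1. Endgame on the intact skeleton: the two aryl CHO groups come from double ortho-lithiation/DMF and the free phenols from thiolate O-demethylation; the C1′–aryl and C1′–isobutyl bonds come from a C1 aldehyde (aryllithium addition, then SN1 methallylation and hydrogenation); the C4–OH comes from a C4 acetyl group (Baeyer–Villiger); the C1–H comes from hydrogenation of a Δ1 alkene.
2. Key disconnection: ring A is opened across C3–C4 and C5–C10 at once (retro intramolecular Diels–Alder), which also opens ring B and leaves an acyclic trienone: (E)-α-methyl enone C4=C5, diene C10=C1–C2=C3, joined by C6–C9.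
3. Enabling feature: ring A (C1–C2–C3–C4–C5–C10) is a six-membered carbocycle whose C4–C5 edge (quaternary C4 with Me and O, tertiary C5) is flanked by C3 and the quaternary C10, and C5/C10 are already bridged by the four-carbon chain C6–C9 of ring B. With Δ1 unsaturation this is the adduct of a tethered enone and a diene, and the C7 stereocentre sits on the tether.
4. Ring order: rings A and B form together in the key step (A by the cycloaddition, B as the tether ring); the benzene ring is bought (1,3,5-trimethoxybenzene).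
5. The trienone comes from (R)-α-terpineol: ozonolytic ring opening gives C5 as an aldehyde (→ Wittig enone) and C10 as a methyl ketone (→ ynoate → syn-methylcupration/iodination → Stille vinylation), with C7 already in place.

Key step: step 8

Assumption: decalin carbons are numbered as in eudesmane (C1 carries the benzylic carbon C1′, C4 the carbinol, C5/C10 the ring fusion, C7 the C11 side chain), α/β mean opposite to/same face as the angular 10-methyl group, TBSO = tert-butyldimethylsilyloxy, and carbinol 22 is used as the mixture of C1′ epimers because that centre is planarised in step 14.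

**Route**

Step 1
Reactants: 1 (R)-(+)-α-terpineol
Product: 2 (R)-α-terpineol tert-butyldimethylsilyl ether
Conditions: TBSOTf, 2,6-lutidine, CH2Cl2, 0 °C to rt
Reagents that add atoms: tert-butyldimethylsilyl triflate, CC(C)(C)[Si](C)(C)OS(=O)(=O)C(F)(F)F
Why: Silyl triflate/hindered base silylation of a tertiary alcohol (silyl ether protection) masks the future C11–OH so that it cannot add oxa-Michael fashion to the enone made in step 6; the C7 stereocentre comes from the chiral pool and is not touched.

Step 2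
Reactants: 2 (R)-α-terpineol tert-butyldimethylsilyl ether
Product: 5 (5R)-7,7-dimethoxy-5-[2-(TBSO)propan-2-yl]heptan-2-one, via methoxy hydroperoxide aldehyde 3 (not isolated), via methoxy hydroperoxide acetal 4 (not isolated)
Conditions: O3, CH2Cl2/MeOH 4:1, −78 °C; p-TsOH·H2O (cat.), rt; NaHCO3, Me2S, rt
Reagents that add atoms: ozone, [O-][O+]=O; methanol, CO
Why: Ozonolysis in methanol (Criegee mechanism) puts the carbonyl oxide on the more substituted alkene carbon, where methanol traps it as the methoxy hydroperoxide, while the aldehyde end alone is acetalised before the reductive work-up, so the ring opens to a chain with differentiated ends (C5 acetal, C10 methyl ketone) in one flask.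

Step 3
Reactants: 5 (5R)-7,7-dimethoxy-5-[2-(TBSO)propan-2-yl]heptan-2-one
Product: 8 methyl (6R)-8,8-dimethoxy-6-[2-(TBSO)propan-2-yl]oct-2-ynoate, via enol phosphate 6 (not isolated), via lithium acetylide 7 (not isolated)
Conditions: LDA (1.1 equiv), THF, −78 °C; ClP(O)(OEt)2; LDA (2.3 equiv), −78 to 0 °C; ClCO2Me, −78 °C
Reagents that add atoms: methyl chloroformate, COC(Cl)=O
Why: Kinetic enolisation on the methyl side, O-phosphorylation and base-induced elimination of the enol phosphate (methyl ketone to terminal alkyne) give the lithium acetylide, which is acylated by the chloroformate; the old ketone methyl carbon becomes C1 and the ester carbon the future C1′.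

Step 4
Reactants: 8 methyl (6R)-8,8-dimethoxy-6-[2-(TBSO)propan-2-yl]oct-2-ynoate
Product: 10 methyl (2E,6R)-2-iodo-8,8-dimethoxy-3-methyl-6-[2-(TBSO)propan-2-yl]oct-2-enoate, via alkenyl methyl cuprate 9 (not isolated)
Conditions: Me2CuLi (1.3 equiv, from MeLi and CuI), THF, −78 °C; then I2, THF, −78 °C
Reagents that add atoms: lithium dimethylcuprate, [Li+].C[Cu-]C; iodine, II
Why: Conjugate syn-carbocupration of an ynoate at −78 °C followed by iodinolysis of the alkenylcopper with retention (cuprate addition–trapping) fixes the tetrasubstituted C10=C1 geometry, with the new methyl cis to iodine and the chain carbon C9 cis to the ester.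

Step 5
Reactants: 10 methyl (2E,6R)-2-iodo-8,8-dimethoxy-3-methyl-6-[2-(TBSO)propan-2-yl]oct-2-enoate
Product: 12 (3R,6E)-8-hydroxy-7-iodo-6-methyl-3-[2-(TBSO)propan-2-yl]oct-6-enal, via allylic alcohol acetal 11 (not isolated)
Conditions: DIBAL-H (2.5 equiv), CH2Cl2, −78 °C; then 1 M HCl, THF, rt
Reagents that add atoms: water, O
Why: DIBAL 1,2-reduction of the enoate gives the allylic alcohol without touching the alkenyl iodide or the alkene geometry, and the acidic work-up hydrolyses only the dimethyl acetal (acetal hydrolysis), a tertiary TBS ether being stable to dilute HCl at rt.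

Step 6
Reactants: 12 (3R,6E)-8-hydroxy-7-iodo-6-methyl-3-[2-(TBSO)propan-2-yl]oct-6-enal
Product: 13 (3E,6R,9E)-11-hydroxy-10-iodo-3,9-dimethyl-6-[2-(TBSO)propan-2-yl]undeca-3,9-dien-2-one
Conditions: Ph3P=C(CH3)C(O)CH3 (1.5 equiv), toluene, 90 °C
Reagents that add atoms: 3-(triphenylphosphoranylidene)butan-2-one, CC(=O)C(C)=P(c1ccccc1)(c1ccccc1)c1ccccc1
Why: Wittig olefination of the aldehyde with a stabilised α-methyl ylide gives the (E)-trisubstituted enone (acetyl trans to the chain) and tolerates the free alcohol and the alkenyl iodide.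

Step 7
Reactants: 13 (3E,6R,9E)-11-hydroxy-10-iodo-3,9-dimethyl-6-[2-(TBSO)propan-2-yl]undeca-3,9-dien-2-one
Product: 14 (3E,6R,9Z)-10-(hydroxymethyl)-3,9-dimethyl-6-[2-(TBSO)propan-2-yl]dodeca-3,9,11-trien-2-one
Conditions: tributyl(vinyl)stannane, Pd(PPh3)4 (5 mol %), CuI (10 mol %), DMF, 40 °C
Reagents that add atoms: tributyl(vinyl)stannane, C=C[Sn](CCCC)(CCCC)CCCC
Why: Stille coupling of the alkenyl iodide occurs with retention of geometry, so the vinyl group (C2=C3) ends cis to the C10 methyl and the tether carbon C9 lies on the outside position of the diene, as the trans ring fusion requires.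

Step 8
Reactants: 14 (3E,6R,9Z)-10-(hydroxymethyl)-3,9-dimethyl-6-[2-(TBSO)propan-2-yl]dodeca-3,9,11-trien-2-one
Product: 15 trans-fused Δ1-octalin: 4α-acetyl-1-(hydroxymethyl)-4β,10β-dimethyl-7β-[2-(TBSO)propan-2-yl]-5αH-octal-1-ene
Conditions: Me2AlCl (2.2 equiv), CH2Cl2, −40 to 0 °C
Reagents that add atoms: none
Why: Me2AlCl first turns the primary OH into an aluminium alkoxide and then activates the enone carbonyl, so that the (E)-α-methyl enone (C4=C5) and the s-cis diene (C10=C1–C2=C3) combine in a concerted, asynchronous [4+2] cycloaddition that forms C5–C10 and C3–C4 together. The closest known reaction type is the Lewis-acid-promoted type-1 intramolecular Diels–Alder reaction of (E)-1,7,9-decatrien-3-ones, which gives trans-fused octalins through the endo transition state. Ring A (C1–C2–C3–C4–C5–C10) closes by the suprafacial cycloaddition itself, and ring B closes as the fused six-membered tether ring (C5–C6–C7–C8–C9–C10) through the C5–C10 bond in a chair. C4, C5 and C10 are set relative to one another by the alkene geometries and the endo rule: the E enone keeps 4-Me cis to C6 and acetyl cis to 5-H, the diene carries the tether outside and the 10-Me inside, and acetyl-endo addition therefore gives the trans fusion with 4β-Me, 10β-Me and 4α-acetyl. The absolute sense comes from C7, whose bulky CMe2OTBS group stays equatorial in the chair tether and so decides which diene face the dienophile reaches. The step needs endo over exo and one diene face; the carbonyl-bound Lewis acid and the α-methyl group (which would sit under the diene in the exo mode) secure the first, the C7 substituent secures the second, and the low temperature avoids a 1,5-hydrogen shift of the (Z)-methyl diene.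

Step 9
Reactants: 15 trans-fused Δ1-octalin
Product: 16 4α-acetyl-1β-(hydroxymethyl)-4β,10β-dimethyl-7β-[2-(TBSO)propan-2-yl]-trans-decalin (1α-H, 5α-H)
Conditions: H2 (1–4 bar), [Ir(cod)(PCy3)(py)]PF6 (5 mol %), CH2Cl2, rt
Reagents that add atoms: none
Why: Homogeneous iridium-catalysed hydrogenation of the hindered trisubstituted alkene (hydroxyl/carbonyl-directed hydrogenation) adds H2 to the α face, which is free of the axial 4β- and 10β-methyl groups and carries the coordinating acetyl group, so C1 forms with 1α-H and an equatorial 1β-CH2OH.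

Step 10
Reactants: 16 4α-acetyl-1β-(hydroxymethyl) decalin
Product: 17 4α-acetoxy-1β-(hydroxymethyl)-4β,10β-dimethyl-7β-[2-(TBSO)propan-2-yl]-trans-decalin
Conditions: mCPBA (3 equiv), NaHCO3, CH2Cl2, rt
Reagents that add atoms: meta-chloroperoxybenzoic acid, OOC(=O)c1cccc(Cl)c1
Why: Baeyer–Villiger oxidation of the methyl ketone proceeds with migration of the tertiary C4 centre and retention of its configuration, turning the activating acetyl group into the 4α-oxygen substituent, and no other oxidisable π-system is present at this stage.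

Step 11
Reactants: 17 4α-acetoxy-1β-(hydroxymethyl) decalin
Product: 18 1β-(hydroxymethyl)-4β,10β-dimethyl-7β-[2-(TBSO)propan-2-yl]-trans-decalin-4α-ol
Conditions: LiAlH4, THF, 0 °C to rt
Reagents that add atoms: none
Why: Hydride reduction cleaves the hindered tertiary acetate (ester reduction) to the free 4α-alcohol without affecting the silyl ether.

Step 12
Reactants: 18 1β-(hydroxymethyl) decalin-4α-ol
Product: 19 4α-hydroxy-4β,10β-dimethyl-7β-[2-(TBSO)propan-2-yl]-trans-decalin-1β-carbaldehyde
Conditions: Dess–Martin periodinane, NaHCO3, CH2Cl2, rt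
Reagents that add atoms: none
Why: Dess–Martin oxidation converts only the primary alcohol into the aldehyde (the tertiary alcohol is inert), and the equatorial 1β-aldehyde is also the thermodynamically preferred C1 epimer.

Step 13
Reactants: 19 decalin-1β-carbaldehyde; 20 1,3,5-trimethoxybenzene
Product: 22 1β-[hydroxy(2,4,6-trimethoxyphenyl)methyl]-4β,10β-dimethyl-7β-[2-(TBSO)propan-2-yl]-trans-decalin-4α-ol (both C1′ epimers), via 2,4,6-trimethoxyphenyllithium 21 (not isolated)
Conditions: 20 (3 equiv), n-BuLi (2.8 equiv), THF, 0 °C to rt; then 19, −78 to −20 °C; aq. NH4Cl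
Reagents that add atoms: none
Why: Directed ortho-lithiation of 1,3,5-trimethoxybenzene between two methoxy groups and 1,2-addition of the aryllithium to the aldehyde (excess reagent covers the free tertiary OH) give the benzylic carbinol, whose new centre need not be controlled because it is planarised in step 14.

Step 14
Reactants: 22 benzylic carbinol (C1′ epimers)
Product: 23 1β-[(1S)-3-methyl-1-(2,4,6-trimethoxyphenyl)but-3-en-1-yl]-4β,10β-dimethyl-7β-[2-(TBSO)propan-2-yl]-trans-decalin-4α-ol
Conditions: 2-methylallyltrimethylsilane (4 equiv), Bi(OTf)3 (5 mol %), CH2Cl2, −40 to 0 °C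
Reagents that add atoms: 2-methylallyltrimethylsilane, CC(=C)C[Si](C)(C)C
Why: Acid-catalysed ionisation of the very electron-rich benzylic alcohol gives a trimethoxybenzyl cation that is captured by the allylsilane (SN1 Hosomi–Sakurai allylation of a benzylic alcohol); in the conformer that minimises allylic 1,3-strain the C1–H bond lies in the cation plane next to an ortho-methoxy group, and the nucleophile adds anti to the quaternary C10 (from the C2 side), which gives the (S)-C1′ centre.

Step 15
Reactants: 23 methallyl compound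
Product: 24 1β-[(1S)-3-methyl-1-(2,4,6-trimethoxyphenyl)butyl]-4β,10β-dimethyl-7β-[2-(TBSO)propan-2-yl]-trans-decalin-4α-ol
Conditions: H2 (1 atm), 10% Pd/C, EtOAc, rt
Reagents that add atoms: none
Why: Heterogeneous hydrogenation of the 1,1-disubstituted alkene turns the methallyl group into the isobutyl group without creating a stereocentre.

Step 16
Reactants: 24 isobutyl compound (TBS ether)
Product: 25 1β-[(1S)-3-methyl-1-(2,4,6-trimethoxyphenyl)butyl]-7β-(2-hydroxypropan-2-yl)-4β,10β-dimethyl-trans-decalin-4α-ol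
Conditions: TBAF, THF, 60 °C
Reagents that add atoms: none
Why: Fluoride-induced cleavage of the tertiary silyl ether (desilylation) frees the C11 alcohol under non-acidic conditions, so neither tertiary alcohol can ionise.

Step 17
Reactants: 25 trimethoxyaryl diol
Product: 27 2,4,6-trimethoxy-5-alkylbenzene-1,3-dicarbaldehyde, via lithium hemiaminal 26 (not isolated)
Conditions: n-BuLi (3.3 equiv), TMEDA, THF, 0 °C; DMF, −78 to 0 °C; n-BuLi (1.5 equiv), 0 °C; DMF; then 1 M HCl
Reagents that add atoms: N,N-dimethylformamide, CN(C)C=O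
Why: Directed ortho-metalation (after O-lithiation of both alcohols) at the ring C–H flanked by two methoxy groups and DMF quench install the first formyl group as its lithium hemiaminal, which is inert to butyllithium and lets the remaining ring C–H, again flanked by two methoxy groups, be lithiated and formylated in the same flask.

Step 18
Reactants: 27 tri-O-methyl ether of the target
Product: 28 target
Conditions: NaSEt (12 equiv), DMF, 120–130 °C; then 1 M HCl
Reagents that add atoms: none
Why: SN2 O-demethylation by thiolate is easy here because each methoxy group is ortho or para to a formyl group (stabilised phenoxide leaving groups) and, being non-acidic, it spares both tertiary alcohols and every stereocentre.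

**Compound list**

1 | (R)-(+)-α-terpineol, 2-[(1R)-4-methylcyclohex-3-en-1-yl]propan-2-ol | CC1=CC[C@@H](CC1)C(C)(C)O | starting material
2 | (R)-α-terpineol tert-butyldimethylsilyl ether | CC1=CC[C@@H](CC1)C(C)(C)O[Si](C)(C)C(C)(C)C | intermediate
3 | methoxy hydroperoxide aldehyde, (3R)-6-hydroperoxy-6-methoxy-3-[2-(TBSO)propan-2-yl]heptanal (C6 epimers) | O=CC[C@@H](CCC(C)(OC)OO)C(C)(C)O[Si](C)(C)C(C)(C)C | intermediate
4 | methoxy hydroperoxide acetal, (5R)-2-hydroperoxy-2,7,7-trimethoxy-5-[2-(TBSO)propan-2-yl]heptane (C2 epimers) | COC(OC)C[C@@H](CCC(C)(OC)OO)C(C)(C)O[Si](C)(C)C(C)(C)C | intermediate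
5 | (5R)-7,7-dimethoxy-5-[2-(TBSO)propan-2-yl]heptan-2-one | COC(OC)C[C@@H](CCC(C)=O)C(C)(C)O[Si](C)(C)C(C)(C)C | intermediate
6 | enol phosphate, diethyl (5R)-7,7-dimethoxy-5-[2-(TBSO)propan-2-yl]hept-1-en-2-yl phosphate | COC(OC)C[C@@H](CCC(=C)OP(=O)(OCC)OCC)C(C)(C)O[Si](C)(C)C(C)(C)C | intermediate
7 | lithium acetylide of (5R)-7,7-dimethoxy-5-[2-(TBSO)propan-2-yl]hept-1-yne | COC(OC)C[C@@H](CCC#C[Li])C(C)(C)O[Si](C)(C)C(C)(C)C | intermediate
8 | methyl (6R)-8,8-dimethoxy-6-[2-(TBSO)propan-2-yl]oct-2-ynoate | COC(OC)C[C@@H](CCC#CC(=O)OC)C(C)(C)O[Si](C)(C)C(C)(C)C | intermediate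
9 | alkenyl methyl cuprate, lithium methyl[(alkenyl)]cuprate with Cu on the ester α-carbon cis to the new 3-methyl group | [Li+].COC(OC)C[C@@H](CC/C(C)=C(/[Cu-]C)C(=O)OC)C(C)(C)O[Si](C)(C)C(C)(C)C | intermediate
10 | methyl (2E,6R)-2-iodo-8,8-dimethoxy-3-methyl-6-[2-(TBSO)propan-2-yl]oct-2-enoate | COC(OC)C[C@@H](CC/C(C)=C(/I)C(=O)OC)C(C)(C)O[Si](C)(C)C(C)(C)C | intermediate
11 | allylic alcohol acetal, (2E,6R)-2-iodo-8,8-dimethoxy-3-methyl-6-[2-(TBSO)propan-2-yl]oct-2-en-1-ol | COC(OC)C[C@@H](CC/C(C)=C(/I)CO)C(C)(C)O[Si](C)(C)C(C)(C)C | intermediate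
12 | (3R,6E)-8-hydroxy-7-iodo-6-methyl-3-[2-(TBSO)propan-2-yl]oct-6-enal | O=CC[C@@H](CC/C(C)=C(/I)CO)C(C)(C)O[Si](C)(C)C(C)(C)C | intermediate
13 | (3E,6R,9E)-11-hydroxy-10-iodo-3,9-dimethyl-6-[2-(TBSO)propan-2-yl]undeca-3,9-dien-2-one | CC(=O)/C(C)=C/C[C@@H](CC/C(C)=C(/I)CO)C(C)(C)O[Si](C)(C)C(C)(C)C | intermediate
14 | (3E,6R,9Z)-10-(hydroxymethyl)-3,9-dimethyl-6-[2-(TBSO)propan-2-yl]dodeca-3,9,11-trien-2-one | CC(=O)/C(C)=C/C[C@@H](CC/C(C)=C(\CO)C=C)C(C)(C)O[Si](C)(C)C(C)(C)C | intermediate
15 | trans-fused Δ1-octalin, 4α-acetyl-1-(hydroxymethyl)-4β,10β-dimethyl-7β-[2-(TBSO)propan-2-yl]-5αH-octal-1-ene | OCC1=CC[C@@](C)(C(C)=O)[C@@H]2C[C@H](C(C)(C)O[Si](C)(C)C(C)(C)C)CC[C@]21C | intermediate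
16 | 4α-acetyl-1β-(hydroxymethyl)-4β,10β-dimethyl-7β-[2-(TBSO)propan-2-yl]-trans-decalin (1α-H, 5α-H) | OC[C@@H]1CC[C@@](C)(C(C)=O)[C@@H]2C[C@H](C(C)(C)O[Si](C)(C)C(C)(C)C)CC[C@]21C | intermediate
17 | 4α-acetoxy-1β-(hydroxymethyl)-4β,10β-dimethyl-7β-[2-(TBSO)propan-2-yl]-trans-decalin | OC[C@@H]1CC[C@@](C)(OC(C)=O)[C@@H]2C[C@H](C(C)(C)O[Si](C)(C)C(C)(C)C)CC[C@]21C | intermediate
18 | 1β-(hydroxymethyl)-4β,10β-dimethyl-7β-[2-(TBSO)propan-2-yl]-trans-decalin-4α-ol | OC[C@@H]1CC[C@@](C)(O)[C@@H]2C[C@H](C(C)(C)O[Si](C)(C)C(C)(C)C)CC[C@]21C | intermediate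
19 | 4α-hydroxy-4β,10β-dimethyl-7β-[2-(TBSO)propan-2-yl]-trans-decalin-1β-carbaldehyde | O=C[C@@H]1CC[C@@](C)(O)[C@@H]2C[C@H](C(C)(C)O[Si](C)(C)C(C)(C)C)CC[C@]21C | intermediate
20 | 1,3,5-trimethoxybenzene | COc1cc(OC)cc(OC)c1 | starting material
21 | 2,4,6-trimethoxyphenyllithium | [Li]c1c(OC)cc(OC)cc1OC | intermediate
22 | 1β-[hydroxy(2,4,6-trimethoxyphenyl)methyl]-4β,10β-dimethyl-7β-[2-(TBSO)propan-2-yl]-trans-decalin-4α-ol (C1′ epimers) | OC(c1c(OC)cc(OC)cc1OC)[C@@H]1CC[C@@](C)(O)[C@@H]2C[C@H](C(C)(C)O[Si](C)(C)C(C)(C)C)CC[C@]21C | intermediate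
23 | 1β-[(1S)-3-methyl-1-(2,4,6-trimethoxyphenyl)but-3-en-1-yl]-4β,10β-dimethyl-7β-[2-(TBSO)propan-2-yl]-trans-decalin-4α-ol | CC(=C)C[C@H](c1c(OC)cc(OC)cc1OC)[C@@H]1CC[C@@](C)(O)[C@@H]2C[C@H](C(C)(C)O[Si](C)(C)C(C)(C)C)CC[C@]21C | intermediate
24 | 1β-[(1S)-3-methyl-1-(2,4,6-trimethoxyphenyl)butyl]-4β,10β-dimethyl-7β-[2-(TBSO)propan-2-yl]-trans-decalin-4α-ol | CC(C)C[C@H](c1c(OC)cc(OC)cc1OC)[C@@H]1CC[C@@](C)(O)[C@@H]2C[C@H](C(C)(C)O[Si](C)(C)C(C)(C)C)CC[C@]21C | intermediate
25 | 1β-[(1S)-3-methyl-1-(2,4,6-trimethoxyphenyl)butyl]-7β-(2-hydroxypropan-2-yl)-4β,10β-dimethyl-trans-decalin-4α-ol | CC(C)C[C@H](c1c(OC)cc(OC)cc1OC)[C@@H]1CC[C@@](C)(O)[C@@H]2C[C@H](C(C)(C)O)CC[C@]21C | intermediate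
26 | lithium hemiaminal, mono-formylated arene as its lithium N,N-dimethylhemiaminal alkoxide (both alcohols as lithium alkoxides) | CC(C)C[C@H](c1c(OC)cc(OC)c(C(O[Li])N(C)C)c1OC)[C@@H]1CC[C@@](C)(O[Li])[C@@H]2C[C@H](C(C)(C)O[Li])CC[C@]21C | intermediate
27 | tri-O-methyl ether of the target | CC(C)C[C@H](c1c(OC)c(C=O)c(OC)c(C=O)c1OC)[C@@H]1CC[C@@](C)(O)[C@@H]2C[C@H](C(C)(C)O)CC[C@]21C | intermediate
28 | target | CC(C)C[C@H](c1c(O)c(C=O)c(O)c(C=O)c1O)[C@@H]1CC[C@@](C)(O)[C@@H]2C[C@H](C(C)(C)O)CC[C@]21C | target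

**Step count and risks**

Total step count: 18. Longest linear sequence: 18 steps (all from 1; 20 enters at step 13).

Steps most likely to fail:

Step 8. Bond formation at the fully substituted diene terminus C10 may be too slow, so that 1,5-hydrogen shift of the (Z)-methyl diene, ionisation of the allylic aluminium alkoxide or erosion of endo selectivity takes over. Fallback (from 13, back at 16): the diene is redesigned so that its polarity matches the tether-imposed regiochemistry. Stille coupling of 13 with (E)-tributyl[2-(phenylsulfanyl)ethenyl]stannane gives the 1-(phenylsulfanyl)triene (3E,6R,9Z,11E)-10-(hydroxymethyl)-3,9-dimethyl-12-(phenylsulfanyl)-6-[2-(TBSO)propan-2-yl]dodeca-3,9,11-trien-2-one F1, in which the sulfur donor makes C10 the nucleophilic diene terminus. Intramolecular Diels–Alder reaction of this donor-activated diene (toluene, 80–110 °C) through the same endo/chair transition state should give the 3α-(phenylsulfanyl) analogue of octalin 15 F2. Raney nickel in ethanol under hydrogen then cleaves the C–S bond and saturates the ring double bond from the α face, rejoining the route at 16.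

Step 14. Capture of the benzylic cation may show poor facial selectivity, or the cation may lose a proton to the styrene or alkylate a second arene. Fallback (from 19, back at 23): the C1′ centre is set by an auxiliary instead. Horner–Wadsworth–Emmons reaction of 19 with diethyl {2-oxo-2-[(4S)-2-oxo-4-phenyl-1,3-oxazolidin-3-yl]ethyl}phosphonate (LiCl, i-Pr2NEt, MeCN) gives the (E)-enoyl oxazolidinone F3. Copper-mediated conjugate addition of 2,4,6-trimethoxyphenylmagnesium bromide (CuBr·SMe2, THF, −20 °C; chelated s-cis imide, aryl adds anti to the 4-phenyl group) gives the (S)-β-aryl imide F4. Transamination with MeNH(OMe)·HCl/AlMe3 gives the Weinreb amide F5, MeMgBr gives the methyl ketone F6, and Wittig methylenation (Ph3P=CH2) gives 23.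

Step 17. The second lithiation may stay incomplete, or butyllithium may attack the hemiaminal-protected first aldehyde, so that mono-aldehyde or over-addition products result. Fallback (from 25, back at 27): both ring positions are first halogenated by electrophilic bromination (NBS, 2 equiv, MeCN, 0 °C) to give the 3′,5′-dibromo derivative of 25 F7, and double bromine–lithium exchange (t-BuLi, THF, −78 °C) followed by DMF gives 27.

Further compounds
F1 | step 8 | (3E,6R,9Z,11E)-10-(hydroxymethyl)-3,9-dimethyl-12-(phenylsulfanyl)-6-[2-(TBSO)propan-2-yl]dodeca-3,9,11-trien-2-one | CC(=O)/C(C)=C/C[C@@H](CC/C(C)=C(\CO)/C=C/Sc1ccccc1)C(C)(C)O[Si](C)(C)C(C)(C)C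
F2 | step 8 | 3α-(phenylsulfanyl) analogue of octalin 15 | OCC1=C[C@@H](Sc2ccccc2)[C@@](C)(C(C)=O)[C@@H]2C[C@H](C(C)(C)O[Si](C)(C)C(C)(C)C)CC[C@]21C
F3 | step 14 | (E)-enoyl oxazolidinone from aldehyde 19 and the (4S)-4-phenyloxazolidinone phosphonate | O=C(/C=C/[C@@H]1CC[C@@](C)(O)[C@@H]2C[C@H](C(C)(C)O[Si](C)(C)C(C)(C)C)CC[C@]21C)N1[C@@H](c2ccccc2)COC1=O
F4 | step 14 | (S)-β-(2,4,6-trimethoxyphenyl) imide | O=C(C[C@H](c1c(OC)cc(OC)cc1OC)[C@@H]1CC[C@@](C)(O)[C@@H]2C[C@H](C(C)(C)O[Si](C)(C)C(C)(C)C)CC[C@]21C)N1[C@@H](c2ccccc2)COC1=O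
F5 | step 14 | Weinreb amide | CON(C)C(=O)C[C@H](c1c(OC)cc(OC)cc1OC)[C@@H]1CC[C@@](C)(O)[C@@H]2C[C@H](C(C)(C)O[Si](C)(C)C(C)(C)C)CC[C@]21C
F6 | step 14 | methyl ketone | CC(=O)C[C@H](c1c(OC)cc(OC)cc1OC)[C@@H]1CC[C@@](C)(O)[C@@H]2C[C@H](C(C)(C)O[Si](C)(C)C(C)(C)C)CC[C@]21C
F7 | step 17 | 3′,5′-dibromo derivative of 25 | CC(C)C[C@H](c1c(OC)c(Br)c(OC)c(Br)c1OC)[C@@H]1CC[C@@](C)(O)[C@@H]2C[C@H](C(C)(C)O)CC[C@]21C
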